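**Plan**

- Retrosynthesis: the three acetates and the O12 silyl group come off first; the ten-membered ring is cut at C4–C5 (alkylborane coupled to a (Z)-α-iodoenoate); the γ-lactone is cut at O–C7 and C17–C8 together; the C6–C9 chain is cut at C8–C9; the cyclohexane is traced back to 2-methoxy-5-methylbenzoic acid.
- Forward order of rings: cyclohexane (from the arene, C1 and C10–C14), then the γ-lactone (step 20), then the ten-membered ring last (step 23).
- Enabling feature: C8 is a ketone flanked by the C9 ether oxygen and the C6–C7 oxirane. This makes C8 (carbonyl) and C7 (oxirane carbon) a 1,2-bis-electrophile matched to the C,O-bis-nucleophile of a propanoate enolate: C17 adds to C8, then the carboxyl oxygen opens the oxirane at C7 and closes the ring O–C19–C17–C8–C7.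
- Stereochemistry: C1 from a prolinol-ether auxiliary; C14, C10, C11 and C12 by substrate control on the cyclohexane; C9 (and the 8,9-syn relay) by Brown alkoxyallylboration; C7 by Sharpless epoxidation followed by inversion; C8 by chelation and C17 in the same step; C2 by chelation-controlled reduction; the C5=C6 geometry by a Z-selective iodo-Wittig reaction and a stereoretentive coupling.

Key step: step 20

Locants are those of the briarane skeleton (C15 = methyl on C1, C16 = ester carbon on C5, C17/C18/C19 = lactone CH, its methyl and its carbonyl, C20 = methyl on C11); β is the face of the cyclohexane that carries C15. PMB = 4-methoxybenzyl, TBS = tert-butyldimethylsilyl, MOM = methoxymethyl, Ipc = isopinocampheyl.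

Assumption: the methylation in step 2 is taken to follow the usual facial preference of prolinol-ether benzamide enolates and to give the (1R) centre drawn from the (S)-auxiliary; if the sense were opposite, the (R)-auxiliary would be used with no other change.

**Route**

Step 1
Reactants: 1 2-methoxy-5-methylbenzoic acid; 2 (S)-2-(methoxymethyl)pyrrolidine
Product: 4 (2-methoxy-5-methylphenyl)[(2S)-2-(methoxymethyl)pyrrolidin-1-yl]methanone, via acid chloride 3 (not isolated)
Conditions: (COCl)2, DMF (cat.), CH2Cl2, 0 °C → rt; then 2, aq. NaOH, CH2Cl2, 0 °C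
Reagents that add atoms: none
Why: Acid chloride formation followed by Schotten–Baumann amidation; no stereocentre is created and the auxiliary centre is untouched.

Step 2
Reactants: 4 benzamide
Product: 6 [(1R)-2-methoxy-1,5-dimethylcyclohexa-2,5-dien-1-yl][(2S)-2-(methoxymethyl)pyrrolidin-1-yl]methanone, via potassium enolate 5 (not isolated)
Conditions: K, NH3 (l), THF, t-BuOH (1 equiv), −78 °C; then MeI, −78 °C
Reagents that add atoms: iodomethane CI
Why: Schultz asymmetric Birch reduction–alkylation: dissolving-metal reduction gives the chelated potassium amide enolate 5, which MeI alkylates on the face turned away from the methoxymethyl arm of the auxiliary, so the quaternary centre C1 is set under auxiliary control.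

Step 3
Reactants: 6 dienyl amide
Product: 7 [(1R)-1,3-dimethyl-6-oxocyclohex-2-en-1-yl][(2S)-2-(methoxymethyl)pyrrolidin-1-yl]methanone
Conditions: 1 M HCl, THF–MeOH, 0 °C → rt
Reagents that add atoms: water O
Why: Acid hydrolysis of the methyl enol ether to the C14 ketone; the C10=C11 double bond cannot move into conjugation across the quaternary carbon.

Step 4
Reactants: 7 keto amide
Product: 8 [(1R,6S)-6-hydroxy-1,3-dimethylcyclohex-2-en-1-yl][(2S)-2-(methoxymethyl)pyrrolidin-1-yl]methanone (14α-alcohol; hydroxyl cis to the amide)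
Conditions: NaBH4, MeOH, −40 °C
Reagents that add atoms: none
Why: Borohydride reduction with axial hydride attack anti to the pseudo-axial carboxamide carbon (polar Felkin–Anh control) places the new C14 hydroxyl cis to the amide.

Step 5
Reactants: 8 hydroxy amide
Product: 9 14-O-PMB ether of 8
Conditions: NaH, 4-MeOC6H4CH2Cl, n-Bu4NI (cat.), DMF, 0 °C → rt
Reagents that add atoms: 4-methoxybenzyl chloride COc1ccc(CCl)cc1
Why: Williamson etherification protects O14 as an ether that can later chelate and be removed oxidatively.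

Step 6
Reactants: 9 PMB ether
Product: 10 C12 allylic alcohols of 9 (both C12 epimers)
Conditions: SeO2 (cat.), t-BuOOH, CH2Cl2, rt
Reagents that add atoms: tert-butyl hydroperoxide CC(C)(C)OO
Why: SeO2-catalysed allylic hydroxylation (ene reaction then 2,3-sigmatropic shift) attacks the ring CH2 on the more substituted olefin terminus (C12); the new carbinol configuration is irrelevant because it is oxidised next.

Step 7
Reactants: 10 allylic alcohols
Product: 11 [(1R,6S)-6-(4-methoxybenzyloxy)-1,3-dimethyl-4-oxocyclohex-2-en-1-yl][(2S)-2-(methoxymethyl)pyrrolidin-1-yl]methanone (C12 enone)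
Conditions: MnO2, CH2Cl2, rt
Reagents that add atoms: none
Why: MnO2 oxidation of the allylic alcohol gives the enone without touching the PMB ether or the amide.

Step 8
Reactants: 11 enone
Product: 13 C12 ketone with 10β-vinyl (10α-H) and 11β-methyl groups; 14α-OPMB; C1 amide, via silyl enol ether 12 (not isolated)
Conditions: CH2=CHMgBr, CuBr·SMe2 (cat.), Me3SiCl, THF, −78 °C; then AcOH–H2O, −78 → 0 °C
Reagents that add atoms: vinylmagnesium bromide C=C[Mg]Br
Why: Copper-catalysed conjugate addition accelerated by Me3SiCl: the vinyl group adds axially to C10 on the β face, anti to the pseudo-axial carboxamide on C1 and to the 14α-ether, and kinetic protonation of silyl enol ether 12 anti to the now axial vinyl group puts the C11 methyl β.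

Step 9
Reactants: 13 ketone
Product: 14 12β-alcohol (axial) of 13
Conditions: LiBH(s-Bu)3, THF, −78 °C; then H2O
Reagents that add atoms: none
Why: The bulky trialkylborohydride attacks the C12 carbonyl equatorially from the α face, the β face being blocked by the axial 10-vinyl group, which gives the 12β-alcohol; prompt reduction also prevents epimerisation at C11.

Step 10
Reactants: 14 alcohol
Product: 15 12β-TBS ether
Conditions: t-BuMe2SiOTf, 2,6-lutidine, CH2Cl2, 0 °C
Reagents that add atoms: tert-butyldimethylsilyl trifluoromethanesulfonate CC(C)(C)[Si](C)(C)OS(=O)(=O)C(F)(F)F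
Why: Silylation with the silyl triflate protects the hindered axial 12-hydroxyl as the ether that is removed last.

Step 11
Reactants: 15 vinyl compound
Product: 17 C9 aldehyde (formyl group β on C10), via vicinal diol 16 (not isolated)
Conditions: OsO4 (cat.), NaIO4, 2,6-lutidine, dioxane–H2O, rt
Reagents that add atoms: sodium periodate [Na+].[O-]I(=O)(=O)=O (oxygen relayed through OsO4)
Why: Lemieux–Johnson cleavage (dihydroxylation to 16, then periodate scission) shortens the vinyl group to the C9 aldehyde; the lutidine buffer guards C10 against epimerisation.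

Step 12
Reactants: 17 aldehyde
Product: 18 (8R,9R)-9-hydroxy-8-(methoxymethoxy) adduct carrying the C6=C7 vinyl group (8,9-syn)
Conditions: CH2=CHCH2OCH2OCH3, s-BuLi, THF, −78 °C; (−)-Ipc2BOMe; BF3·OEt2; then 17, −78 °C; NaOH, H2O2, 0 °C
Reagents that add atoms: allyl methoxymethyl ether C=CCOCOC
Why: Brown alkoxyallylboration through a chair six-membered transition state: the (Z)-γ-alkoxyallyl geometry gives the 8,9-syn relationship, and the isopinocampheyl groups derived from (+)-α-pinene direct attack to the aldehyde face that gives the (9R) carbinol.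

Step 13
Reactants: 18 alcohol
Product: 19 9-O-PMB ether of 18
Conditions: NaH, 4-MeOC6H4CH2Cl, n-Bu4NI (cat.), THF–DMF, 0 °C → rt
Reagents that add atoms: 4-methoxybenzyl chloride COc1ccc(CCl)cc1
Why: Williamson etherification turns O9 into the chelating ether needed in steps 18 to 20.

Step 14
Reactants: 19 amide
Product: 20 C2 vinyl ketone (C1 now carries C(=O)CH=CH2, that is C2, C3 and C4)
Conditions: CH2=CHLi, THF, −78 → −20 °C; inverse quench into 1 M HCl, 0 °C
Reagents that add atoms: vinyllithium [Li]C=C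
Why: Ketone synthesis by addition of an organolithium to a tertiary amide: the tetrahedral lithium adduct is held by the methoxymethyl arm until the acidic quench, which releases the vinyl ketone and protonates the freed auxiliary so that it cannot add to the enone.

Step 15
Reactants: 20 vinyl ketone
Product: 21 (2R)-allylic alcohol
Conditions: Zn(BH4)2, Et2O, −30 °C
Reagents that add atoms: none
Why: Chelation-controlled 1,2-reduction: zinc bridges the C2 carbonyl and the 14-ether oxygen and hydride enters from the exposed face (that of C15), which sets (2R), the 2,14-syn relationship of the target.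

Step 16
Reactants: 21 allylic alcohol
Product: 22 2-O-PMB ether
Conditions: NaH, 4-MeOC6H4CH2Cl, n-Bu4NI (cat.), THF–DMF, 0 °C → rt
Reagents that add atoms: 4-methoxybenzyl chloride COc1ccc(CCl)cc1
Why: Williamson etherification protects the allylic C2 hydroxyl before the epoxidation and oxidation steps.

Step 17
Reactants: 22 MOM ether
Product: 23 (8R,9R)-C8 allylic alcohol
Conditions: ZnBr2, n-PrSH, CH2Cl2, 0 °C
Reagents that add atoms: none
Why: Lewis acid-assisted acetal exchange with the thiol cleaves the methoxymethyl ether selectively and frees the C8 allylic alcohol; benzyl-type and silyl ethers are retained.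

Step 18
Reactants: 23 allylic alcohol
Product: 24 (7R,8S,9R)-6,7-epoxy-8-ol
Conditions: Ti(Oi-Pr)4, L-(+)-diisopropyl tartrate, t-BuOOH, 4 Å molecular sieves, CH2Cl2, −20 °C
Reagents that add atoms: tert-butyl hydroperoxide CC(C)(C)OO
Why: Sharpless asymmetric epoxidation: the L-(+)-tartrate catalyst delivers oxygen to the face of C6=C7 that gives the (7R)-oxirane, the 8,9-syn carbinol is the fast-reacting (matched) epimer and leads to the erythro epoxy alcohol, and the allylic ether olefin C3=C4 is not epoxidised.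

Step 19
Reactants: 24 epoxy alcohol
Product: 25 (7R,9R)-6,7-epoxy-8-ketone
Conditions: Dess–Martin periodinane, CH2Cl2, 0 °C → rt
Reagents that add atoms: none
Why: Dess–Martin oxidation converts the C8 carbinol into the ketone under non-basic conditions that leave the oxirane and the C9 centre intact.

Step 20
Reactants: 25 epoxy ketone
Product: 27 hydroxymethyl γ-lactone (ring O–C19–C17–C8–C7 configured as in the target; 8α-OH; C18 cis to 8-OH; C6 as CH2OH on C7), via aldol adduct 26 (not isolated)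
Conditions: Zn, CH3CHBrCO2t-Bu, THF, rt (Reformatsky reagent, excess Zn filtered off); then 25, −20 → 0 °C; then camphorsulfonic acid, CH2Cl2, 0 °C → rt
Reagents that add atoms: tert-butyl 2-bromopropanoate CC(Br)C(=O)OC(C)(C)C
Why: The zinc enolate adds to the C8 carbonyl (Reformatsky aldol) and, on acidification, the tert-butyl ester carbonyl oxygen of adduct 26 opens the protonated oxirane at C7 with loss of 2-methylpropene, so the C17–C8 and O–C7 bonds arise in one flask; the closest known reactions are Reformatsky additions to α-alkoxy ketones and the acid-mediated lactonisation of γ,δ-epoxy tert-butyl esters. The γ-lactone closes by 5-exo-tet attack on the oxirane. C8 is set by the Cram chelate, in which zinc bridges the C8 carbonyl and the C9 PMB ether oxygen and C17 enters on the face of H-9, the face also preferred with respect to the oxirane (C7–O bond anti to the nucleophile). C17 follows from an open transition state in which the enolate carboxyl carbon lies synclinal to the carbonyl oxygen on the side of the small oxirane and H-17 sits between C7 and C9. C7 is set by inversion of the (7R)-oxirane made in step 18. The step needs carbonyl addition to outrun enolisation at C9 and opening of the oxirane by enolate or bromide (weakly basic zinc enolate, low temperature, zinc-free reagent), and 5-exo closure to outrun 6-endo closure (attack at the more substituted oxirane carbon under acid).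

Step 21
Reactants: 27 hydroxymethyl lactone
Product: 28 C6 aldehyde
Conditions: Dess–Martin periodinane, CH2Cl2, 0 °C
Reagents that add atoms: none
Why: Dess–Martin oxidation of the primary C6 alcohol; the tertiary 8-hydroxyl cannot be oxidised.

Step 22
Reactants: 28 aldehyde
Product: 29 methyl (Z)-2-iodoenoate (C16 ester and iodine on C5; C5=C6)
Conditions: Ph3P=CHCO2Me, N-iodosuccinimide, CH2Cl2, −20 °C; then 28, −20 °C → rt
Reagents that add atoms: methyl (triphenylphosphoranylidene)acetate COC(=O)C=P(c1ccccc1)(c1ccccc1)c1ccccc1; N-iodosuccinimide O=C1CCC(=O)N1I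
Why: Wittig olefination with the iodo-ylide made in the flask; as a stabilised ylide it places the ester trans to C7 and so gives the (Z)-α-iodoenoate that carries the C5=C6 geometry of the target.

Step 23
Reactants: 29 iodoenoate
Product: 31 ten-membered carbocycle (2,9,14-tris-PMB ether and 12-TBS ether of the deacetylated target), via alkylborane 30 (not isolated)
Conditions: 9-BBN, THF, rt; then Pd(dppf)Cl2 (cat.), AsPh3 (cat.), Cs2CO3, DMF–THF–H2O, 0.002 M, rt
Reagents that add atoms: none
Why: Anti-Markovnikov hydroboration of the C3=C4 vinyl group followed by intramolecular B-alkyl Suzuki–Miyaura coupling forms C4–C5 with retention of the iodoalkene geometry and closes the ten-membered ring.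

Step 24
Reactants: 31 tris-PMB ether
Product: 32 2,9,14-triol (12-TBS ether)
Conditions: DDQ, CH2Cl2–pH 7 buffer, 0 °C → rt
Reagents that add atoms: none
Why: Oxidative cleavage of the three PMB ethers by DDQ in buffered wet solvent, which also hydrolyses any anisylidene acetal formed with the 8-hydroxyl; the TBS ether, the enoate and the lactone are inert.

Step 25
Reactants: 32 triol
Product: 33 2,9,14-triacetate 12-TBS ether
Conditions: Ac2O, pyridine, 4-(dimethylamino)pyridine (cat.), CH2Cl2, rt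
Reagents that add atoms: acetic anhydride CC(=O)OC(C)=O
Why: Acylation of the three secondary alcohols; the tertiary 8-hydroxyl is too hindered to react and O12 is still silylated.

Step 26
Reactants: 33 silyl ether
Product: 34 CNP0233742.2 (target)
Conditions: HF·pyridine, THF–pyridine, 0 °C → rt
Reagents that add atoms: none
Why: Fluoride-mediated desilylation frees the 12β-hydroxyl and gives the target without touching the acetates.

**Compound list**

1 | 2-methoxy-5-methylbenzoic acid | COc1ccc(C)cc1C(=O)O | starting material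
2 | (S)-2-(methoxymethyl)pyrrolidine | COC[C@@H]1CCCN1 | starting material
3 | 2-methoxy-5-methylbenzoyl chloride | COc1ccc(C)cc1C(Cl)=O | intermediate (not isolated)
4 | (2-methoxy-5-methylphenyl)[(2S)-2-(methoxymethyl)pyrrolidin-1-yl]methanone | COc1ccc(C)cc1C(=O)N1CCC[C@H]1COC | intermediate
5 | potassium enolate of the 1,4-dihydrobenzamide | COC1=CCC(C)=CC1=C([O-])N1CCC[C@H]1COC.[K+] | intermediate (not isolated)
6 | [(1R)-2-methoxy-1,5-dimethylcyclohexa-2,5-dien-1-yl][(2S)-2-(methoxymethyl)pyrrolidin-1-yl]methanone | COC1=CCC(C)=C[C@@]1(C)C(=O)N1CCC[C@H]1COC | intermediate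
7 | [(1R)-1,3-dimethyl-6-oxocyclohex-2-en-1-yl][(2S)-2-(methoxymethyl)pyrrolidin-1-yl]methanone | O=C1CCC(C)=C[C@@]1(C)C(=O)N1CCC[C@H]1COC | intermediate
8 | [(1R,6S)-6-hydroxy-1,3-dimethylcyclohex-2-en-1-yl][(2S)-2-(methoxymethyl)pyrrolidin-1-yl]methanone | O[C@H]1CCC(C)=C[C@@]1(C)C(=O)N1CCC[C@H]1COC | intermediate
9 | 14-O-PMB ether of 8 | COc1ccc(CO[C@H]2CCC(C)=C[C@@]2(C)C(=O)N2CCC[C@H]2COC)cc1 | intermediate
10 | C12 allylic alcohols of 9 (both C12 epimers) | COc1ccc(CO[C@H]2CC(O)C(C)=C[C@@]2(C)C(=O)N2CCC[C@H]2COC)cc1 | intermediate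
11 | C12 enone, [(1R,6S)-6-(4-methoxybenzyloxy)-1,3-dimethyl-4-oxocyclohex-2-en-1-yl] amide | COc1ccc(CO[C@H]2CC(=O)C(C)=C[C@@]2(C)C(=O)N2CCC[C@H]2COC)cc1 | intermediate
12 | C12 trimethylsilyl enol ether with 10β-vinyl group | C=C[C@H]2C(C)=C(O[Si](C)(C)C)C[C@H](OCc1ccc(OC)cc1)[C@]2(C)C(=O)N1CCC[C@H]1COC | intermediate (not isolated)
13 | C12 ketone, 10β-vinyl, 11β-methyl, 14α-OPMB, C1 amide | C=C[C@H]2[C@@H](C)C(=O)C[C@H](OCc1ccc(OC)cc1)[C@]2(C)C(=O)N1CCC[C@H]1COC | intermediate
14 | 12β-alcohol of 13 | C=C[C@H]2[C@@H](C)[C@@H](O)C[C@H](OCc1ccc(OC)cc1)[C@]2(C)C(=O)N1CCC[C@H]1COC | intermediate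
15 | 12β-TBS ether | C=C[C@H]2[C@@H](C)[C@@H](O[Si](C)(C)C(C)(C)C)C[C@H](OCc1ccc(OC)cc1)[C@]2(C)C(=O)N1CCC[C@H]1COC | intermediate
16 | vicinal diol from the vinyl group (C9 epimers) | OCC(O)[C@H]2[C@@H](C)[C@@H](O[Si](C)(C)C(C)(C)C)C[C@H](OCc1ccc(OC)cc1)[C@]2(C)C(=O)N1CCC[C@H]1COC | intermediate (not isolated)
17 | C9 aldehyde | O=C[C@H]2[C@@H](C)[C@@H](O[Si](C)(C)C(C)(C)C)C[C@H](OCc1ccc(OC)cc1)[C@]2(C)C(=O)N1CCC[C@H]1COC | intermediate
18 | (8R,9R)-9-hydroxy-8-(methoxymethoxy) alkoxyallylation adduct | C=C[C@@H](OCOC)[C@H](O)[C@H]2[C@@H](C)[C@@H](O[Si](C)(C)C(C)(C)C)C[C@H](OCc1ccc(OC)cc1)[C@]2(C)C(=O)N1CCC[C@H]1COC | intermediate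
19 | 9-O-PMB ether of 18 | C=C[C@@H](OCOC)[C@H](OCc1ccc(OC)cc1)[C@H]2[C@@H](C)[C@@H](O[Si](C)(C)C(C)(C)C)C[C@H](OCc1ccc(OC)cc1)[C@]2(C)C(=O)N1CCC[C@H]1COC | intermediate
20 | C2 vinyl ketone | C=C[C@@H](OCOC)[C@H](OCc1ccc(OC)cc1)[C@H]2[C@@H](C)[C@@H](O[Si](C)(C)C(C)(C)C)C[C@H](OCc1ccc(OC)cc1)[C@]2(C)C(=O)C=C | intermediate
21 | (2R)-allylic alcohol | C=C[C@@H](OCOC)[C@H](OCc1ccc(OC)cc1)[C@H]2[C@@H](C)[C@@H](O[Si](C)(C)C(C)(C)C)C[C@H](OCc1ccc(OC)cc1)[C@]2(C)[C@H](O)C=C | intermediate
22 | 2-O-PMB ether of 21 | C=C[C@@H](OCOC)[C@H](OCc1ccc(OC)cc1)[C@H]2[C@@H](C)[C@@H](O[Si](C)(C)C(C)(C)C)C[C@H](OCc1ccc(OC)cc1)[C@]2(C)[C@H](OCc1ccc(OC)cc1)C=C | intermediate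
23 | (8R,9R)-C8 allylic alcohol | C=C[C@@H](O)[C@H](OCc1ccc(OC)cc1)[C@H]2[C@@H](C)[C@@H](O[Si](C)(C)C(C)(C)C)C[C@H](OCc1ccc(OC)cc1)[C@]2(C)[C@H](OCc1ccc(OC)cc1)C=C | intermediate
24 | (7R,8S,9R)-6,7-epoxy-8-ol | C1O[C@H]1[C@@H](O)[C@H](OCc1ccc(OC)cc1)[C@H]2[C@@H](C)[C@@H](O[Si](C)(C)C(C)(C)C)C[C@H](OCc1ccc(OC)cc1)[C@]2(C)[C@H](OCc1ccc(OC)cc1)C=C | intermediate
25 | (7R,9R)-6,7-epoxy-8-ketone | C1O[C@H]1C(=O)[C@H](OCc1ccc(OC)cc1)[C@H]2[C@@H](C)[C@@H](O[Si](C)(C)C(C)(C)C)C[C@H](OCc1ccc(OC)cc1)[C@]2(C)[C@H](OCc1ccc(OC)cc1)C=C | intermediate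
26 | aldol adduct, tert-butyl ester with C8 tertiary alcohol and intact oxirane | C1O[C@H]1[C@@](O)([C@@H](C)C(=O)OC(C)(C)C)[C@H](OCc1ccc(OC)cc1)[C@H]2[C@@H](C)[C@@H](O[Si](C)(C)C(C)(C)C)C[C@H](OCc1ccc(OC)cc1)[C@]2(C)[C@H](OCc1ccc(OC)cc1)C=C | intermediate (not isolated)
27 | hydroxymethyl γ-lactone | OC[C@@H]1OC(=O)[C@H](C)[C@@]1(O)[C@H](OCc1ccc(OC)cc1)[C@H]2[C@@H](C)[C@@H](O[Si](C)(C)C(C)(C)C)C[C@H](OCc1ccc(OC)cc1)[C@]2(C)[C@H](OCc1ccc(OC)cc1)C=C | intermediate
28 | C6 aldehyde | O=C[C@@H]1OC(=O)[C@H](C)[C@@]1(O)[C@H](OCc1ccc(OC)cc1)[C@H]2[C@@H](C)[C@@H](O[Si](C)(C)C(C)(C)C)C[C@H](OCc1ccc(OC)cc1)[C@]2(C)[C@H](OCc1ccc(OC)cc1)C=C | intermediate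
29 | methyl (Z)-2-iodoenoate | COC(=O)/C(I)=C/[C@@H]1OC(=O)[C@H](C)[C@@]1(O)[C@H](OCc1ccc(OC)cc1)[C@H]2[C@@H](C)[C@@H](O[Si](C)(C)C(C)(C)C)C[C@H](OCc1ccc(OC)cc1)[C@]2(C)[C@H](OCc1ccc(OC)cc1)C=C | intermediate
30 | C4 alkyl-9-BBN borane | COC(=O)/C(I)=C/[C@@H]1OC(=O)[C@H](C)[C@@]1(O)[C@H](OCc1ccc(OC)cc1)[C@H]2[C@@H](C)[C@@H](O[Si](C)(C)C(C)(C)C)C[C@H](OCc1ccc(OC)cc1)[C@]2(C)[C@H](OCc1ccc(OC)cc1)CCB1C2CCCC1CCC2 | intermediate (not isolated)
31 | ten-membered carbocycle, 2,9,14-tris-PMB ether 12-TBS ether | COC(=O)/C1=C/[C@@H]2OC(=O)[C@H](C)[C@@]2(O)[C@H](OCc3ccc(OC)cc3)[C@H]2[C@@H](C)[C@@H](O[Si](C)(C)C(C)(C)C)C[C@H](OCc3ccc(OC)cc3)[C@]2(C)[C@H](OCc3ccc(OC)cc3)CC1 | intermediate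
32 | 2,9,14-triol 12-TBS ether | COC(=O)/C1=C/[C@@H]2OC(=O)[C@H](C)[C@@]2(O)[C@H](O)[C@H]2[C@@H](C)[C@@H](O[Si](C)(C)C(C)(C)C)C[C@H](O)[C@]2(C)[C@H](O)CC1 | intermediate
33 | 2,9,14-triacetate 12-TBS ether | COC(=O)/C1=C/[C@@H]2OC(=O)[C@H](C)[C@@]2(O)[C@H](OC(C)=O)[C@H]2[C@@H](C)[C@@H](O[Si](C)(C)C(C)(C)C)C[C@H](OC(C)=O)[C@]2(C)[C@H](OC(C)=O)CC1 | intermediate
34 | CNP0233742.2 | COC(=O)/C1=C/[C@@H]2OC(=O)[C@H](C)[C@@]2(O)[C@H](OC(C)=O)[C@H]2[C@@H](C)[C@@H](O)C[C@H](OC(C)=O)[C@]2(C)[C@H](OC(C)=O)CC1 | target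

**Totals**

Total step count: 26. Longest linear sequence: 26 steps (from 2-methoxy-5-methylbenzoic acid).

**Steps most likely to fail**

Step 23 (ring closure). Transmetalation onto the hindered iodoenoate may be slow, so that protodeboronation, β-hydride elimination and intermolecular coupling outrun closure of the strained ten-membered ring. Fallback, from 29 back to 31: Stille coupling with tributyl(vinyl)stannane (Pd2(dba)3, AsPh3, CuI, DMF) would give the 5-vinyl dienoate F1. Ring-closing metathesis between its C5 vinyl group and the C2 vinyl group (second-generation Grubbs catalyst, RuCl2(=CHPh)(H2IMes)(PCy3), toluene, high dilution) would close the ring as the cyclic 3,5-dienoate F2. Diimide (2-nitrobenzenesulfonyl hydrazide, Et3N) would then saturate only the disubstituted C3=C4 bond and return the route at 31.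

Step 20 (lactone annulation). Facial selectivity at C8 may be poor if the zinc chelate is incomplete, the ketone may enolise at C9, and the oxirane may open early or migrate toward the C8 alkoxide. Fallback, from 23 back to 27: Dess–Martin oxidation would give the C8 vinyl ketone F3, and chelation-controlled addition of BrZnCH(CH3)CO2t-Bu the tertiary alcohol F4. Iodolactonisation (I2, NaHCO3, MeCN, 0 °C), which is cis-selective for 3-hydroxy-4-pentenoates and in which the tert-butyl ester cyclises with loss of 2-methylpropene, would give the iodomethyl lactone F5. CF3CO2Ag followed by mild methanolysis would exchange iodine for hydroxyl at C6 and return the route at 27.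

Step 14 (amide to vinyl ketone). The neopentyl amide may resist addition of the organolithium, and the freed enone may polymerise or take up the auxiliary amine during the quench. Fallback, from 19 back to 20: reduction with LiH2NBH3 (THF, 0 °C → rt) would give the C2 primary alcohol F6, Dess–Martin oxidation the C2 aldehyde F7, and addition of CH2=CHMgBr the C2 allylic alcohols F8 (both epimers); a second Dess–Martin oxidation would return the route at 20.

**Further compounds**

F1 | step 23 | 5-vinyl dienoate | COC(=O)/C(C=C)=C/[C@@H]1OC(=O)[C@H](C)[C@@]1(O)[C@H](OCc1ccc(OC)cc1)[C@H]2[C@@H](C)[C@@H](O[Si](C)(C)C(C)(C)C)C[C@H](OCc1ccc(OC)cc1)[C@]2(C)[C@H](OCc1ccc(OC)cc1)C=C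
F2 | step 23 | ten-membered cyclic 3,5-dienoate (C3=C4 geometry inconsequential) | COC(=O)/C1=C/[C@@H]2OC(=O)[C@H](C)[C@@]2(O)[C@H](OCc3ccc(OC)cc3)[C@H]2[C@@H](C)[C@@H](O[Si](C)(C)C(C)(C)C)C[C@H](OCc3ccc(OC)cc3)[C@]2(C)[C@H](OCc3ccc(OC)cc3)C=C1
F3 | step 20 | C8 vinyl ketone | C=CC(=O)[C@H](OCc1ccc(OC)cc1)[C@H]2[C@@H](C)[C@@H](O[Si](C)(C)C(C)(C)C)C[C@H](OCc1ccc(OC)cc1)[C@]2(C)[C@H](OCc1ccc(OC)cc1)C=C
F4 | step 20 | tert-butyl ester tertiary alcohol (Reformatsky adduct) | C=C[C@@](O)([C@@H](C)C(=O)OC(C)(C)C)[C@H](OCc1ccc(OC)cc1)[C@H]2[C@@H](C)[C@@H](O[Si](C)(C)C(C)(C)C)C[C@H](OCc1ccc(OC)cc1)[C@]2(C)[C@H](OCc1ccc(OC)cc1)C=C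
F5 | step 20 | iodomethyl γ-lactone | IC[C@@H]1OC(=O)[C@H](C)[C@@]1(O)[C@H](OCc1ccc(OC)cc1)[C@H]2[C@@H](C)[C@@H](O[Si](C)(C)C(C)(C)C)C[C@H](OCc1ccc(OC)cc1)[C@]2(C)[C@H](OCc1ccc(OC)cc1)C=C
F6 | step 14 | C2 primary alcohol | C=C[C@@H](OCOC)[C@H](OCc1ccc(OC)cc1)[C@H]2[C@@H](C)[C@@H](O[Si](C)(C)C(C)(C)C)C[C@H](OCc1ccc(OC)cc1)[C@]2(C)CO
F7 | step 14 | C2 aldehyde | C=C[C@@H](OCOC)[C@H](OCc1ccc(OC)cc1)[C@H]2[C@@H](C)[C@@H](O[Si](C)(C)C(C)(C)C)C[C@H](OCc1ccc(OC)cc1)[C@]2(C)C=O
F8 | step 14 | C2 allylic alcohols (both C2 epimers) | C=C[C@@H](OCOC)[C@H](OCc1ccc(OC)cc1)[C@H]2[C@@H](C)[C@@H](O[Si](C)(C)C(C)(C)C)C[C@H](OCc1ccc(OC)cc1)[C@]2(C)C(O)C=C
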